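**Plan**
The retrosynthesis first cuts the two aryl–prenyl bonds C8–C1'' and C6–C1'', then the C2–C1' bond between the pyranone and the dimethoxyphenyl ring.
The feature behind the first cut: on ring A the C7 phenol is flanked by its two ortho carbons, C6 and C8, and both carry the same 3-methylbut-2-enyl group, the substitution that aromatic prenyltransferases produce on flavanone A rings.
Forward: rings A and C come ready-made in 7-hydroxychromone, ring B is joined at C2 by asymmetric conjugate addition of an arylboronic acid, and no ring is formed anywhere in the route.
The two prenyl groups are then transferred from two molecules of dimethylallyl diphosphate by two regiospecific prenyltransferases in one pot, C8 first and C6 second.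
The only stereocentre, C2 (S), is set by the chiral Pd/pyridine-oxazoline catalyst in the conjugate addition and afterwards meets only neutral or buffered conditions.

Key step: step 5

Remark: the (R)-ligand in step 2 is assigned by analogy, since the (S)-ligand adds aryl groups to cyclic enones to give (R)-β-aryl ketones and the same enone face corresponds to 2R in a flavanone; the sense is to be confirmed on 5 by chiroptical comparison.
Remark: 7 is drawn as the free acid but is prepared, stored and used as its tris-ammonium salt.
Remark: step 5 consumes two molecules of 7 per molecule of 5, one for each prenyl group, and each enzyme stage is run with an excess; step 4 is therefore run on a scale that supplies at least three equivalents of 7 relative to 5.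
Remark: the two enzymes of step 5 are taken as recombinant proteins (the plant enzyme as a yeast microsomal fraction, the fungal enzyme as purified soluble protein); their expression is not counted as a synthetic step.

**Step 1**
Reactants: 1 7-hydroxychromone
Product: 2 7-(triisopropylsilyloxy)chromone
Conditions: TIPSCl, imidazole, DMF, rt
Reagents that add atoms: triisopropylsilyl chloride, CC(C)[Si](Cl)(C(C)C)C(C)C
Why: Silylation of a phenol with a trialkylsilyl chloride and imidazole is routine, the C7 hydroxyl is the only nucleophile, and the bulky triisopropylsilyl ether is chosen to survive the warm, wet, weakly acidic medium of step 2 while keeping the acidic phenol away from the cationic palladium catalyst.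

**Step 2**
Reactants: 2 7-(triisopropylsilyloxy)chromone; 3 3,4-dimethoxyphenylboronic acid
Product: 4 (2S)-3',4'-dimethoxy-7-(triisopropylsilyloxy)flavanone
Conditions: Pd(OCOCF3)2 (cat.), (R)-t-BuPyOx (cat.), NH4PF6, H2O, ClCH2CH2Cl, 60 °C
Reagents that add atoms: none
Why: Pd(II)-catalysed asymmetric conjugate addition of arylboronic acids to chromones is an established flavanone synthesis (aryl transfer from boron to palladium, insertion of the C2=C3 bond, protonation of the palladium enolate by water), and the new C2 stereocentre is set in the insertion step by the tert-butyl group of the pyridine-oxazoline ligand, which blocks one face of the bound enone so that the (R)-ligand should deliver the aryl group to give 2S.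

**Step 3**
Reactants: 4 (2S)-3',4'-dimethoxy-7-(triisopropylsilyloxy)flavanone
Product: 5 (2S)-7-hydroxy-3',4'-dimethoxyflavanone
Conditions: TBAF, AcOH, THF, 0 °C
Reagents that add atoms: none
Why: Fluoride cleavage of an aryl silyl ether is fast here because the electron-poor 7-aryloxide leaves silicon readily, and the acetic acid buffer protonates the phenoxide at once so that C2 never meets free base and the pyranone is not opened by a retro-oxa-Michael reaction.

**Step 4**
Reactants: 6 prenyl bromide (1-bromo-3-methylbut-2-ene)
Product: 7 dimethylallyl diphosphate
Conditions: (n-Bu4N)3HP2O7, MeCN, 0 °C to rt; Dowex 50W-X8 (NH4+ form), aq. NH4HCO3; cellulose chromatography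
Reagents that add atoms: tris(tetrabutylammonium) hydrogen diphosphate, CCCC[N+](CCCC)(CCCC)CCCC.CCCC[N+](CCCC)(CCCC)CCCC.CCCC[N+](CCCC)(CCCC)CCCC.OP(=O)([O-])OP(=O)([O-])[O-]
Why: SN2 alkylation of inorganic diphosphate by a primary allylic halide in acetonitrile is the standard preparation of allylic diphosphates, the unhindered C1 being attacked directly without allylic transposition, and cation exchange then gives the water-soluble ammonium salt needed for the enzymes.

**Step 5**
Reactants: 5 (2S)-7-hydroxy-3',4'-dimethoxyflavanone; 7 dimethylallyl diphosphate (two molar equivalents are consumed, one in each transfer)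
Product: 9 (2S)-7-hydroxy-3',4'-dimethoxy-6,8-diprenylflavanone, via 8-monoprenyl flavanone 8 (not isolated)
Conditions: (i) SfN8DT-1 (flavanone 8-dimethylallyltransferase, yeast microsomes), 7 (1.5 equiv), MgCl2, Tris·HCl pH 7.5, 5% DMSO, 30 °C; (ii) 7-DMATS (soluble fungal prenyltransferase), 7 (1.5 equiv), CaCl2, same pot, 30 °C; EtOAc extraction at pH 7
Reagents that add atoms: dimethylallyl diphosphate (7, the second molar equivalent, which supplies the C6 prenyl group), CC(C)=CCOP(=O)(O)OP(=O)(O)O
Why: Proposed new method: in each active site the C–O bond of one molecule of 7 is ionised and the dimethylallyl cation, paired with diphosphate, is captured at its C1 by ring A of the C7 phenol(ate), through C8 in the first enzyme (giving 8) and through C6 in the second (giving 9), each Wheland intermediate being rearomatised by loss of the ring proton (enzymatic Friedel–Crafts alkylation). The closest known reaction types are the C8-dimethylallylation of naringenin-type flavanones by membrane-bound plant flavanone 8-dimethylallyltransferases and the C6-dimethylallylation of flavanones by soluble fungal tryptophan prenyltransferases; the two transfers in sequence on one 5-deoxyflavanone with a methylated B ring have not been shown. No ring is closed and no stereocentre is created: C2 should stay (S) because at pH 7.5 and 30 °C neither enolisation at C3 nor retro-oxa-Michael opening of the pyranone is expected, and without acid the ortho-prenyl phenol does not cyclise to a chroman. The step needs C- over O-alkylation, bonding through C1 and not C3 of the allyl unit, and substitution at C8 and C6 only; the first two are supplied by the enzyme pockets, which hold the cation over the ring carbon. The third is supplied by the substrate: the C7 hydroxyl is the only phenol, both of its ortho carbons carry hydrogen, C5 is meta to it and adjacent to the carbonyl-bearing C4a, and ring B has only methyl ethers, so no third position is activated and the reaction should stop at two prenyl groups. Adding the C6 enzyme with its own charge of 7 only after the C8 transfer is complete fixes the order, so the narrow-specificity plant enzyme always meets the unprenylated acceptor.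

**Compound list**
1 | 7-hydroxychromone (7-hydroxy-4H-chromen-4-one) | O=c1ccoc2cc(O)ccc12 | starting material
2 | 7-(triisopropylsilyloxy)chromone | O=c1ccoc2cc(O[Si](C(C)C)(C(C)C)C(C)C)ccc12 | intermediate
3 | 3,4-dimethoxyphenylboronic acid | COc1ccc(B(O)O)cc1OC | starting material
4 | (2S)-3',4'-dimethoxy-7-(triisopropylsilyloxy)flavanone [(2S)-2-(3,4-dimethoxyphenyl)-7-(triisopropylsilyloxy)chroman-4-one] | COc1ccc([C@@H]2CC(=O)c3ccc(O[Si](C(C)C)(C(C)C)C(C)C)cc3O2)cc1OC | intermediate
5 | (2S)-7-hydroxy-3',4'-dimethoxyflavanone [(2S)-2-(3,4-dimethoxyphenyl)-7-hydroxychroman-4-one] | COc1ccc([C@@H]2CC(=O)c3ccc(O)cc3O2)cc1OC | intermediate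
6 | prenyl bromide (1-bromo-3-methylbut-2-ene) | CC(C)=CCBr | starting material
7 | dimethylallyl diphosphate (3-methylbut-2-enyl diphosphate, free-acid form) | CC(C)=CCOP(=O)(O)OP(=O)(O)O | intermediate
8 | (2S)-7-hydroxy-3',4'-dimethoxy-8-prenylflavanone [(2S)-2-(3,4-dimethoxyphenyl)-7-hydroxy-8-(3-methylbut-2-enyl)chroman-4-one] | COc1ccc([C@@H]2CC(=O)c3ccc(O)c(CC=C(C)C)c3O2)cc1OC | intermediate
9 | (2S)-7-hydroxy-3',4'-dimethoxy-6,8-diprenylflavanone [(2S)-2-(3,4-dimethoxyphenyl)-7-hydroxy-6,8-bis(3-methylbut-2-enyl)chroman-4-one] | COc1ccc([C@@H]2CC(=O)c3cc(CC=C(C)C)c(O)c(CC=C(C)C)c3O2)cc1OC | target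

**Step count**
Total steps: 5.
Longest linear sequence: 4 steps (steps 1, 2, 3 and 5); step 4 is a one-step side branch.

**Steps most likely to fail**

1. Step 5. The plant enzyme may not accept the 3',4'-di-O-methylated 5-deoxyflavanone, the fungal enzyme may not turn over the 8-prenylated intermediate so that the reaction stalls after one transfer, or O-prenylation of the C7 hydroxyl may compete. The fallback uses known chemistry, sets out from 5 and returns at 9. Ring A of 5 is iodinated at both phenol-ortho carbons with benzyltrimethylammonium dichloroiodate and NaHCO3 in CH2Cl2–MeOH, where the phenoxide ring reacts far faster than the dimethoxyphenyl ring, to give (2S)-7-hydroxy-6,8-diiodo-3',4'-dimethoxyflavanone F1. The phenol is silylated with TBSCl and imidazole in DMF to (2S)-7-(tert-butyldimethylsilyloxy)-6,8-diiodo-3',4'-dimethoxyflavanone F2. A twofold Stille coupling with tributyl(3-methylbut-2-enyl)stannane under neutral conditions (Pd(PPh3)4, DMF, 90 °C) should then give (2S)-7-(tert-butyldimethylsilyloxy)-3',4'-dimethoxy-6,8-diprenylflavanone F3 with linear prenyl groups. Buffered fluoride (TBAF, AcOH, THF, 0 °C) releases 9 without acid, so the chroman is not formed, and without free base, so C2 is preserved.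

2. Step 2. Enantioselectivity may erode, or the addition may stall, because the 7-silyloxy group makes the chromone a poorer acceptor and the electron-rich boronic acid is prone to protodeboronation and homocoupling; the silyl ether may also be partly lost in the wet medium. The fallback sets out from 2 (with 3) and returns at 4. The addition is run without asymmetric induction using Pd(OCOCF3)2 and 2,2'-bipyridine under otherwise the same conditions to give racemic 3',4'-dimethoxy-7-(triisopropylsilyloxy)flavanone F4. This is resolved by preparative HPLC on an amylose tris(3,5-dimethylphenylcarbamate) phase into 4 and (2R)-3',4'-dimethoxy-7-(triisopropylsilyloxy)flavanone F5, which is set aside. Stereochemistry then comes from separation and not from catalyst control.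

3. Step 4. The allylic bromide may ionise or eliminate before substitution, and the allylic diphosphate may hydrolyse during ion exchange and chromatography, so that little pure material is recovered. The fallback sets out from 6 and returns at 7 and builds the diphosphate in two stages. Displacement with tetrabutylammonium dihydrogen phosphate in MeCN gives the more robust dimethylallyl phosphate F6. Its second phosphoryl group is added enzymatically with isopentenyl phosphate kinase, ATP and MgCl2 at pH 7.5, which forms 7 directly in the buffer used for step 5 and removes the need to isolate it.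

**Further compounds**
F1 | step 5 | (2S)-7-hydroxy-6,8-diiodo-3',4'-dimethoxyflavanone | COc1ccc([C@@H]2CC(=O)c3cc(I)c(O)c(I)c3O2)cc1OC
F2 | step 5 | (2S)-7-(tert-butyldimethylsilyloxy)-6,8-diiodo-3',4'-dimethoxyflavanone | COc1ccc([C@@H]2CC(=O)c3cc(I)c(O[Si](C)(C)C(C)(C)C)c(I)c3O2)cc1OC
F3 | step 5 | (2S)-7-(tert-butyldimethylsilyloxy)-3',4'-dimethoxy-6,8-diprenylflavanone | COc1ccc([C@@H]2CC(=O)c3cc(CC=C(C)C)c(O[Si](C)(C)C(C)(C)C)c(CC=C(C)C)c3O2)cc1OC
F4 | step 2 | racemic 3',4'-dimethoxy-7-(triisopropylsilyloxy)flavanone | COc1ccc(C2CC(=O)c3ccc(O[Si](C(C)C)(C(C)C)C(C)C)cc3O2)cc1OC
F5 | step 2 | (2R)-3',4'-dimethoxy-7-(triisopropylsilyloxy)flavanone | COc1ccc([C@H]2CC(=O)c3ccc(O[Si](C(C)C)(C(C)C)C(C)C)cc3O2)cc1OC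
F6 | step 4 | dimethylallyl phosphate (3-methylbut-2-enyl dihydrogen phosphate) | CC(C)=CCOP(=O)(O)O
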